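**Retrosynthetic overview**

- The C2–C3 bond of the heptan-3-one chain (ketone carbon C3 to the CH2 that lies β to the trioxygenated ring B) is made by C-acylation of a lactone enolate with 5-(4-methoxyphenyl)pentanoyl chloride. In the same pot the lactone is opened and its carbonyl carbon is expelled as CO2, which gives the unprotected target directly.
- Enabling feature: the C2′ hydroxyl oxygen of ring B, ring carbons C2′ and C1′, the benzylic C1 and C2 of the chain can be closed, with one extra carbonyl carbon, to a six-membered lactone ring (3,4-dihydrocoumarin). In that ring chain C2 is the acidic α-carbon (lactone C3), the C2′ phenol is masked, and the extra carbon is traceless.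
- Precursors: 7-hydroxy-8-methoxy-3,4-dihydro-2H-chromen-2-one (one step from 2-methoxyresorcinol and acrylic acid) and the acid chloride (one step from the commercial acid). No protecting groups are used; the C4′ phenol is carried as its lithium phenoxide.
- Ring order: both benzene rings are bought; the lactone ring is closed in step 1 and opened again in step 3; the target has no stereocentre.

Key step: step 3

Remark: the open hydroxy ketone may equilibrate with its cyclic hemiketal (a 2-substituted chroman-2-ol); the hydroxy ketone form is the one named and drawn.

**Route**

Step 1
Reactants: 1 2-methoxybenzene-1,3-diol (2-methoxyresorcinol); 2 acrylic acid (prop-2-enoic acid)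
Product: 3 7-hydroxy-8-methoxy-3,4-dihydro-2H-chromen-2-one
Conditions: Amberlyst-15, toluene, reflux, Dean–Stark
Reagents that add atoms: none
Why: Acid-catalysed Friedel–Crafts conjugate hydroarylation of acrylic acid at C4 of the resorcinol (ortho to one hydroxyl and para to the other, C4 and C6 being equivalent), followed by lactonisation onto the neighbouring hydroxyl with azeotropic removal of water, is the known solid-acid route from resorcinols to 7-hydroxy-3,4-dihydrocoumarins, and no stereocentre is formed.

Step 2
Reactants: 4 5-(4-methoxyphenyl)pentanoic acid
Product: 5 5-(4-methoxyphenyl)pentanoyl chloride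
Conditions: (COCl)2, cat. DMF, CH2Cl2, 0 °C to rt; volatiles removed in vacuo
Reagents that add atoms: oxalyl chloride, O=C(Cl)C(=O)Cl
Why: Acid chloride formation through the Vilsmeier-type chloroiminium catalyst gives only gaseous by-products, so the evaporated residue should be usable directly, and the anisole ring is inert in the absence of a Lewis acid.

Step 3
Reactants: 3 7-hydroxy-8-methoxy-3,4-dihydro-2H-chromen-2-one (2.2 equiv); 5 5-(4-methoxyphenyl)pentanoyl chloride (1.0 equiv)
Product: 9 1-(2,4-dihydroxy-3-methoxyphenyl)-7-(4-methoxyphenyl)heptan-3-one, via dilithium dianion 6 (not isolated), via keto lactone 7 (not isolated), via keto acid 8 (not isolated)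
Conditions: 3 added to LDA (4.5 equiv), THF, −78 °C; then 5, −78 to 0 °C; then degassed 1 M aq NaOH, rt; then aq HCl to pH 1, 50 °C; under Ar
Reagents that add atoms: none
Why: LDA removes the C7 phenolic proton and then one C3 proton of the lactone, and the carbon terminus of the resulting phenoxide/enolate dianion 6 attacks the acid chloride 5 (crossed Claisen C-acylation of a lithium lactone enolate), the β-keto lactone 7 being deprotonated at once by a second equivalent of 6, which prevents a second acylation. Hydroxide then opens the aryl lactone and frees the C2′ phenol, and acidification gives the β-keto acid 8, which should lose CO2 through the usual six-membered cyclic transition state to the enol of 9, so that the lactone carbonyl carbon serves as a traceless activating group and water contributes only hydrogen to 9. The closest known reaction type is the acylation of ester and lactone lithium enolates with acid chlorides followed by ketonic hydrolysis and decarboxylation of the α-acyl lactone (acetoacetic ester logic). No ring is closed (the lactone ring is opened), and the only stereocentre, C3 of 7 and C2 of 8, is formed racemic and is erased by the decarboxylation, so no stereocontrol is required. The step needs acylation at the enolate carbon and not at the enolate or phenoxide oxygen, and it must outrun self-condensation and ketene-forming fragmentation of the aryl ester enolate; the lithium counter-ion in THF at −78 °C, the addition of 3 to an excess of base, the poor leaving-group ability and low electrophilicity of the phenoxide-bearing lactone, the hindrance of diisopropylamine and the excess of 6 should secure this. Any O-acylated material is an aryl or enol ester that the NaOH stage returns to 4 and to the hydroxy acid of 3, so such errors cost material but should not contaminate 9.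

**Compound list**

1 | 2-methoxybenzene-1,3-diol (2-methoxyresorcinol) | COc1c(O)cccc1O | starting material
2 | acrylic acid (prop-2-enoic acid) | C=CC(=O)O | starting material
3 | 7-hydroxy-8-methoxy-3,4-dihydro-2H-chromen-2-one | O=C1CCc2ccc(O)c(OC)c2O1 | intermediate
4 | 5-(4-methoxyphenyl)pentanoic acid | COc1ccc(CCCCC(=O)O)cc1 | starting material
5 | 5-(4-methoxyphenyl)pentanoyl chloride | COc1ccc(CCCCC(=O)Cl)cc1 | intermediate
6 | dilithium 8-methoxy-4H-chromene-2,7-bis(olate) (phenoxide/enolate dianion of 3) | [Li+].[Li+].[O-]C1=CCc2ccc([O-])c(OC)c2O1 | intermediate
7 | rac-7-hydroxy-8-methoxy-3-[5-(4-methoxyphenyl)pentanoyl]-3,4-dihydro-2H-chromen-2-one (one stereocentre at C3, racemic and enolisable; present as its enolate salt) | COc1ccc(CCCCC(=O)C2Cc3ccc(O)c(OC)c3OC2=O)cc1 | intermediate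
8 | rac-2-[(2,4-dihydroxy-3-methoxyphenyl)methyl]-7-(4-methoxyphenyl)-3-oxoheptanoic acid (one stereocentre at C2, racemic) | COc1ccc(CCCCC(=O)C(Cc2ccc(O)c(OC)c2O)C(=O)O)cc1 | intermediate
9 | 1-(2,4-dihydroxy-3-methoxyphenyl)-7-(4-methoxyphenyl)heptan-3-one (achiral) | COc1ccc(CCCCC(=O)CCc2ccc(O)c(OC)c2O)cc1 | target

**Step count and risks**

Total step count: 3. Longest linear sequence: 2 steps (step 1 then step 3, or step 2 then step 3).

Steps most likely to fail, in order of risk:

Step 3 (key step). The aryl ester enolate may fragment to a ketene or condense with a second molecule of lactone before it is acylated, and O-acylation may compete with C-acylation. The fallback sets out from 3. Deprotonation with LDA in the presence of TMSCl (in situ quench, THF, −78 °C) should trap the dianion as the neutral ketene silyl acetal trimethyl{[8-methoxy-7-(trimethylsilyloxy)-4H-chromen-2-yl]oxy}silane F1. A Mukaiyama-type C-acylation of F1 with 5 (cat. ZnCl2, CH2Cl2, 0 °C to rt) should then give, with loss of chlorotrimethylsilane, rac-8-methoxy-3-[5-(4-methoxyphenyl)pentanoyl]-7-(trimethylsilyloxy)-3,4-dihydro-2H-chromen-2-one F2. Its aryl silyl ether should fall off in the aqueous NaOH stage of step 3, where the route is rejoined at 7 and continues to 8 and 9.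

Step 1. Ring acylation (a Fries-type path to the isomeric chroman-4-one), twofold alkylation at C4 and C6, or polymerisation of acrylic acid may compete with the hydroarylation and lactonisation. The fallback sets out from 1. A Pechmann-type condensation with ethyl propiolate (ZnCl2, 90 °C) should give 7-hydroxy-8-methoxy-2H-chromen-2-one F3, in which C–C bond formation and ring closure are unambiguous. Hydrogenation of its C3=C4 bond (H2, Pd/C, EtOAc, rt) comes back to the route at 3.

Step 2. Hydrogen chloride or oxalyl chloride carried over in the unpurified acid chloride may quench part of the dianion, and deprotonation of the acid chloride to a ketene by residual amide base may divert it to O-acylation. The fallback sets out from 4. Activation with 1,1'-carbonyldiimidazole (THF, rt) should give the isolable acyl imidazolide 1-(1H-imidazol-1-yl)-5-(4-methoxyphenyl)pentan-1-one F4, a neutral acyl donor of another class. It is freed from imidazole by a cold aqueous wash and used in place of 5 in step 3, where the route is rejoined at 7.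

Further compounds
F1 | step 3 | trimethyl{[8-methoxy-7-(trimethylsilyloxy)-4H-chromen-2-yl]oxy}silane | COc1c(O[Si](C)(C)C)ccc2c1OC(O[Si](C)(C)C)=CC2
F2 | step 3 | rac-8-methoxy-3-[5-(4-methoxyphenyl)pentanoyl]-7-(trimethylsilyloxy)-3,4-dihydro-2H-chromen-2-one | COc1ccc(CCCCC(=O)C2Cc3ccc(O[Si](C)(C)C)c(OC)c3OC2=O)cc1
F3 | step 1 | 7-hydroxy-8-methoxy-2H-chromen-2-one | COc1c(O)ccc2ccc(=O)oc12
F4 | step 2 | 1-(1H-imidazol-1-yl)-5-(4-methoxyphenyl)pentan-1-one | COc1ccc(CCCCC(=O)n2ccnc2)cc1
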